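Side-chain numbering runs from C1′ (the CH2 on pyrone C6) to C11′ (the benzylic CH2). After unmasking O4, the retrosynthesis cuts C5′–C6′: this bond ties a plain CH2 (C5′) to the Z-trisubstituted C6′=C7′ alkene, bears no stereocentre and lies outside the 2-pyranone ring, so a pyrone acid one carbon longer (as its N-hydroxyphthalimide ester) can be joined there to a Z-alkenyl iodide by decarboxylative sp3–sp2 coupling.
The acid half is cut at C4′–C5′ (Johnson–Claisen, which also sets C2′=C3′) and at C1′–C2′ (vinylogous aldol with methacrolein); the 2-pyranone ring is cut at O1–C2 (lactonisation), C5–C6 (dianion acylation) and C3–C4 (Claisen acylation).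
The iodide half is cut at C8′–C9′ into a (Z)-3-iodo-2-methylallyl bromide and an (E)-alkenylmagnesium reagent.
Forward: the pyranone ring is built first (steps 1–3), its C6 methyl is grown to the redox-active ester (steps 4–7), the iodide is made in parallel (steps 8–11), the halves are joined at C5′–C6′ (step 12) and the MOM group is removed (step 13).
Stereochemistry: the target has no stereocentre; 2′E comes from the chair Johnson–Claisen, 6′Z from hydroxyl-directed anti-carbomagnesiation of propargyl alcohol, 9′E from syn-hydrozirconation, and each geometry is carried on with retention.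

Key step: step 12

Assumption: the carbinol centre made in step 4 is formed racemic and is erased in step 5, and the CH centres of 3 and 5 are enolisable, so none of them needs control.

Step 1
Reactants: 1 methyl methoxyacetate; 2 propanoyl chloride
Product: 3 methyl 2-methoxy-3-oxopentanoate (racemic)
Conditions: 1 (2.0 equiv), LiN(i-Pr)2 (2.0 equiv), THF, −78 °C; 2 (1.0 equiv), −78 °C; aq. NH4Cl
Reagents that add atoms: none
Why: Crossed Claisen acylation, in which the lithium enolate of 1 is C-acylated by the acid chloride at −78 °C and the second equivalent of enolate deprotonates the more acidic β-keto ester, protecting it from a second acylation.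

Step 2
Reactants: 3 methyl 2-methoxy-3-oxopentanoate; 4 N-methoxy-N-methylacetamide
Product: 6 4-hydroxy-3-methoxy-5,6-dimethyl-2H-pyran-2-one, via methyl 2-methoxy-4-methyl-3,5-dioxohexanoate 5 (not isolated)
Conditions: LiN(i-Pr)2 (2.2 equiv), THF, −78 → 0 °C; 4, −78 → 0 °C; 1 M HCl; crude 5, DBU (1.5 equiv), toluene, 80 °C; 1 M HCl
Reagents that add atoms: none
Why: β-Keto ester dianion acylation followed by lactonisation: the γ-carbon of the dianion is the more nucleophilic site and is acylated once by the Weinreb amide, and DBU then closes the C5 enol oxygen onto the methyl ester (6-exo-trig) to give the aromatic 4-hydroxy-2-pyranone.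

Step 3
Reactants: 6 4-hydroxy-3-methoxy-5,6-dimethyl-2H-pyran-2-one
Product: 7 3-methoxy-4-(methoxymethoxy)-5,6-dimethyl-2H-pyran-2-one
Conditions: MOMCl, i-Pr2NEt, CH2Cl2, 0 °C → rt
Reagents that add atoms: chloromethyl methyl ether, COCCl
Why: O-alkylation of the vinylogous acid with the hard electrophile MOMCl under amine base should favour the 4-alkoxy-2-pyranone over the isomeric 2-alkoxy-4-pyranone, which can be separated if it forms.

Step 4
Reactants: 7 3-methoxy-4-(methoxymethoxy)-5,6-dimethyl-2H-pyran-2-one; 8 methacrolein
Product: 10 6-(2-hydroxy-3-methylbut-3-en-1-yl)-3-methoxy-4-(methoxymethoxy)-5-methyl-2H-pyran-2-one (racemic), via 6-(lithiomethyl)-3-methoxy-4-(methoxymethoxy)-5-methyl-2H-pyran-2-one 9 (not isolated)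
Conditions: LiN(i-Pr)2 (1.1 equiv), THF, −78 °C; 8 (1.5 equiv, freshly distilled), −78 °C; AcOH, −78 °C
Reagents that add atoms: none
Why: Vinylogous aldol addition: only the C6 methyl gives a dienolate conjugated through C5=C6 and C3=C4 to the lactone carbonyl, and this lithium dienolate should add 1,2 to the enal through its exocyclic carbon at −78 °C, restoring the pyranone; the new carbinol centre is racemic and is lost in step 5.

Step 5
Reactants: 10 6-(2-hydroxy-3-methylbut-3-en-1-yl)-3-methoxy-4-(methoxymethoxy)-5-methyl-2H-pyran-2-one; 11 trimethyl orthoacetate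
Product: 13 methyl (4E)-6-[3-methoxy-4-(methoxymethoxy)-5-methyl-2-oxo-2H-pyran-6-yl]-4-methylhex-4-enoate, via mixed ketene acetal 12 (not isolated)
Conditions: 11 (10 equiv), EtCO2H (cat.), toluene, 110 °C, MeOH distilled off
Reagents that add atoms: none
Why: Johnson–Claisen rearrangement: orthoester exchange and loss of methanol give the allyl ketene acetal 12, whose chair [3,3] shift keeps the pyranylmethyl group equatorial and so should deliver the (E)-trisubstituted C2′=C3′ alkene together with the C4′–C5′ bond and the ester carbon.

Step 6
Reactants: 13 methyl (4E)-6-[3-methoxy-4-(methoxymethoxy)-5-methyl-2-oxo-2H-pyran-6-yl]-4-methylhex-4-enoate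
Product: 14 (4E)-6-[3-methoxy-4-(methoxymethoxy)-5-methyl-2-oxo-2H-pyran-6-yl]-4-methylhex-4-enoic acid
Conditions: Me3SnOH (4 equiv), ClCH2CH2Cl, 70 °C; cold 0.1 M HCl wash
Reagents that add atoms: trimethyltin hydroxide, C[Sn](C)(C)O
Why: Trimethyltin hydroxide ester cleavage is near-neutral and selective for unhindered methyl esters, so the pyranone lactone and the MOM vinylogous ester, both open to attack by aqueous hydroxide, should be spared.

Step 7
Reactants: 14 (4E)-6-[3-methoxy-4-(methoxymethoxy)-5-methyl-2-oxo-2H-pyran-6-yl]-4-methylhex-4-enoic acid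
Product: 15 1,3-dioxoisoindolin-2-yl (4E)-6-[3-methoxy-4-(methoxymethoxy)-5-methyl-2-oxo-2H-pyran-6-yl]-4-methylhex-4-enoate
Conditions: N-hydroxyphthalimide, N,N′-diisopropylcarbodiimide, DMAP (cat.), CH2Cl2, rt
Reagents that add atoms: N-hydroxyphthalimide, O=C1c2ccccc2C(=O)N1O
Why: Steglich-type carbodiimide esterification gives the redox-active ester under neutral conditions that leave the pyranone, the MOM group and the E alkene untouched.

Step 8
Reactants: 16 prop-2-yn-1-ol
Product: 18 (2Z)-3-iodo-2-methylprop-2-en-1-ol, via 4-methyl-2,5-dihydro-1,2-oxamagnesole 17 (not isolated)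
Conditions: MeMgBr (2.5 equiv), CuI (10 mol%), THF/Et2O, −10 °C → rt; I2, −78 → 0 °C
Reagents that add atoms: methylmagnesium bromide, C[Mg]Br; iodine, II
Why: Copper-catalysed anti-carbomagnesiation of the propargylic magnesium alkoxide places magnesium on C3 within a five-membered chelate and methyl on C2 from the opposite side, so iodinolysis of the C–Mg bond with retention should give the iodide with iodine cis to CH2OH (Z).

Step 9
Reactants: 18 (2Z)-3-iodo-2-methylprop-2-en-1-ol
Product: 19 (1Z)-3-bromo-1-iodo-2-methylprop-1-ene
Conditions: CBr4, PPh3, CH2Cl2, 0 °C (product kept cold and dark, used promptly)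
Reagents that add atoms: carbon tetrabromide, BrC(Br)(Br)Br
Why: Appel bromination replaces the primary allylic hydroxyl by SN2 displacement at CH2 under neutral conditions, without allylic transposition or loss of the Z geometry.

Step 10
Reactants: 20 but-2-yn-1-ylbenzene
Product: 22 [(2E)-3-iodobut-2-en-1-yl]benzene, via chloridobis(cyclopentadienyl)[(2E)-4-phenylbut-2-en-2-yl]zirconium 21 (not isolated)
Conditions: Cp2Zr(H)Cl (1.5 equiv), THF, 50 °C; I2, THF, 0 °C
Reagents that add atoms: iodine, II
Why: Hydrozirconation adds Zr–H syn across the alkyne, warming with a slight excess of the hydride equilibrates zirconium onto the less hindered methyl-bearing carbon, and iodinolysis with retention should give the (E)-iodide with the benzylic CH2 trans to iodine.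

Step 11
Reactants: 22 [(2E)-3-iodobut-2-en-1-yl]benzene; 19 (1Z)-3-bromo-1-iodo-2-methylprop-1-ene
Product: 25 [(2E,5Z)-6-iodo-3,5-dimethylhexa-2,5-dien-1-yl]benzene, via [(2Z)-4-phenylbut-2-en-2-yl]lithium 23 (not isolated), via bromido[(2E)-4-phenylbut-2-en-2-yl]magnesium 24 (not isolated)
Conditions: 22, t-BuLi (1.95 equiv), Et2O, −78 °C; MgBr2·OEt2 (1.2 equiv), −78 → −20 °C; 19 (1.3 equiv), Li2CuCl4 (5 mol%), THF, −78 → 0 °C
Reagents that add atoms: none
Why: Iodine–lithium exchange with retention, transmetalation to magnesium and copper-catalysed Grignard allylic substitution: in THF at low temperature the alkenylmagnesium should displace the primary allylic bromide at its CH2 carbon much faster than the alkenyl C–I bond of 19 reacts, forming C8′–C9′ with both alkene geometries kept.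

Step 12
Reactants: 15 1,3-dioxoisoindolin-2-yl (4E)-6-[3-methoxy-4-(methoxymethoxy)-5-methyl-2-oxo-2H-pyran-6-yl]-4-methylhex-4-enoate; 25 [(2E,5Z)-6-iodo-3,5-dimethylhexa-2,5-dien-1-yl]benzene
Product: 26 3-methoxy-4-(methoxymethoxy)-5-methyl-6-[(2E,6Z,9E)-3,7,9-trimethyl-11-phenylundeca-2,6,9-trien-1-yl]-2H-pyran-2-one (4-O-(methoxymethyl)lehualide A)
Conditions: 15 (1.5 equiv), 25 (1.0 equiv), NiCl2·6H2O (20 mol%), 2,2′-bipyridine (20 mol%), AgNO3 (0.3 equiv), DMF, rt, undivided cell, Mg anode/reticulated vitreous carbon cathode, constant current (ca. 2.5 F per mol of 25)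
Reagents that add atoms: none
Why: The silver-coated cathode reduces the divalent nickel–bipyridine complex to low-valent nickel, which adds oxidatively to the C–I bond of 25 with retention, while single-electron reduction of ester 15 releases phthalimide anion, CO2 and the primary C5′ radical that nickel captures before reductive elimination forms C5′–C6′; the magnesium anode supplies the electrons. The closest known reaction type is the nickel-electrocatalytic decarboxylative alkenylation of N-hydroxyphthalimide esters with alkenyl halides used to assemble polyene terpenoids, and a primary alkyl ester with a trisubstituted alkenyl iodide lies within it. No ring is closed and no stereocentre is formed, so the step only has to preserve the 2′E, 6′Z and 9′E geometries. The 6′Z geometry should be kept because oxidative addition and reductive elimination at nickel are stereoretentive, and the C5′ radical is a simple homoallylic radical whose only rearrangement (reversible 3-exo closure onto C2′=C3′) is degenerate. Cross-coupling should win over radical dimerisation and over reduction of the iodide because 15 is used in modest excess and constant-current electrolysis keeps the radical concentration low. The MOM-masked pyranone is reduced only at potentials well beyond those of the nickel catalyst and the ester, so it should stay a spectator.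

Step 13
Reactants: 26 4-O-(methoxymethyl)lehualide A
Product: 27 lehualide A, 4-hydroxy-3-methoxy-5-methyl-6-[(2E,6Z,9E)-3,7,9-trimethyl-11-phenylundeca-2,6,9-trien-1-yl]-2H-pyran-2-one
Conditions: HCl (ca. 0.5 M) in MeOH/THF, 0 °C → rt
Reagents that add atoms: none
Why: Acid-catalysed transacetalisation: the MOM acetal on the acidic vinylogous-acid oxygen is far more labile than an alkyl MOM ether and should be exchanged to dimethoxymethane by dilute methanolic HCl under conditions too mild to protonate the trisubstituted alkenes of the skipped triene.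

Compound list
1 | methyl methoxyacetate | COCC(=O)OC | starting material
2 | propanoyl chloride | CCC(=O)Cl | starting material
3 | methyl 2-methoxy-3-oxopentanoate (racemic, enolisable C2) | CCC(=O)C(OC)C(=O)OC | intermediate
4 | N-methoxy-N-methylacetamide | CC(=O)N(C)OC | starting material
5 | methyl 2-methoxy-4-methyl-3,5-dioxohexanoate (stereoisomer and tautomer mixture, not isolated) | COC(=O)C(OC)C(=O)C(C)C(C)=O | intermediate
6 | 4-hydroxy-3-methoxy-5,6-dimethyl-2H-pyran-2-one | COc1c(O)c(C)c(C)oc1=O | intermediate
7 | 3-methoxy-4-(methoxymethoxy)-5,6-dimethyl-2H-pyran-2-one | COc1c(OCOC)c(C)c(C)oc1=O | intermediate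
8 | methacrolein (2-methylprop-2-enal) | CC(=C)C=O | starting material
9 | 6-(lithiomethyl)-3-methoxy-4-(methoxymethoxy)-5-methyl-2H-pyran-2-one (lithium dienolate drawn in its C-lithio form, not isolated) | [Li]Cc1oc(=O)c(OC)c(OCOC)c1C | intermediate
10 | 6-(2-hydroxy-3-methylbut-3-en-1-yl)-3-methoxy-4-(methoxymethoxy)-5-methyl-2H-pyran-2-one (racemic) | COc1c(OCOC)c(C)c(CC(O)C(C)=C)oc1=O | intermediate
11 | trimethyl orthoacetate (1,1,1-trimethoxyethane) | CC(OC)(OC)OC | starting material
12 | 3-methoxy-6-{2-[(1-methoxyethenyl)oxy]-3-methylbut-3-en-1-yl}-4-(methoxymethoxy)-5-methyl-2H-pyran-2-one (mixed ketene acetal, racemic, not isolated) | COc1c(OCOC)c(C)c(CC(OC(=C)OC)C(C)=C)oc1=O | intermediate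
13 | methyl (4E)-6-[3-methoxy-4-(methoxymethoxy)-5-methyl-2-oxo-2H-pyran-6-yl]-4-methylhex-4-enoate | COc1c(OCOC)c(C)c(C/C=C(\C)CCC(=O)OC)oc1=O | intermediate
14 | (4E)-6-[3-methoxy-4-(methoxymethoxy)-5-methyl-2-oxo-2H-pyran-6-yl]-4-methylhex-4-enoic acid | COc1c(OCOC)c(C)c(C/C=C(\C)CCC(=O)O)oc1=O | intermediate
15 | 1,3-dioxoisoindolin-2-yl (4E)-6-[3-methoxy-4-(methoxymethoxy)-5-methyl-2-oxo-2H-pyran-6-yl]-4-methylhex-4-enoate | COc1c(OCOC)c(C)c(C/C=C(\C)CCC(=O)ON2C(=O)c3ccccc3C2=O)oc1=O | intermediate
16 | prop-2-yn-1-ol (propargyl alcohol) | OCC#C | starting material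
17 | 4-methyl-2,5-dihydro-1,2-oxamagnesole (chelated alkenylmagnesium alkoxide, not isolated) | CC1=C[Mg]OC1 | intermediate
18 | (2Z)-3-iodo-2-methylprop-2-en-1-ol (iodine cis to CH2OH) | I/C=C(/C)CO | intermediate
19 | (1Z)-3-bromo-1-iodo-2-methylprop-1-ene (iodine cis to CH2Br) | I/C=C(/C)CBr | intermediate
20 | but-2-yn-1-ylbenzene (1-phenylbut-2-yne) | CC#CCc1ccccc1 | starting material
21 | chloridobis(cyclopentadienyl)[(2E)-4-phenylbut-2-en-2-yl]zirconium (zirconium trans to the benzylic CH2, not isolated) | Cl[Zr](C1C=CC=C1)(C1C=CC=C1)/C(C)=C/Cc1ccccc1 | intermediate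
22 | [(2E)-3-iodobut-2-en-1-yl]benzene (iodine trans to the benzylic CH2) | I/C(C)=C/Cc1ccccc1 | intermediate
23 | [(2Z)-4-phenylbut-2-en-2-yl]lithium (lithium trans to the benzylic CH2; the descriptor is Z only because lithium ranks below methyl; not isolated) | [Li]/C(C)=C/Cc1ccccc1 | intermediate
24 | bromido[(2E)-4-phenylbut-2-en-2-yl]magnesium (magnesium trans to the benzylic CH2, not isolated) | Br[Mg]/C(C)=C/Cc1ccccc1 | intermediate
25 | [(2E,5Z)-6-iodo-3,5-dimethylhexa-2,5-dien-1-yl]benzene | I/C=C(/C)C/C(C)=C/Cc1ccccc1 | intermediate
26 | 3-methoxy-4-(methoxymethoxy)-5-methyl-6-[(2E,6Z,9E)-3,7,9-trimethyl-11-phenylundeca-2,6,9-trien-1-yl]-2H-pyran-2-one | COc1c(OCOC)c(C)c(C/C=C(\C)CC/C=C(/C)C/C(C)=C/Cc2ccccc2)oc1=O | intermediate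
27 | lehualide A, 4-hydroxy-3-methoxy-5-methyl-6-[(2E,6Z,9E)-3,7,9-trimethyl-11-phenylundeca-2,6,9-trien-1-yl]-2H-pyran-2-one | COc1c(O)c(C)c(C/C=C(\C)CC/C=C(/C)C/C(C)=C/Cc2ccccc2)oc1=O | target

Total step count: 13.
Longest linear sequence: 9 steps (steps 1–7, 12 and 13); the iodide branch (steps 8–11) joins at step 12.

Steps most likely to fail

Step 12. The primary C5′ radical may dimerise or be reduced before nickel captures it, the alkenyl iodide may be hydrodehalogenated at the cathode, or the alkenylnickel intermediate may lose its Z geometry. The fallback forms the same C5′–C6′ bond without electrolysis, by nickel-catalysed decarboxylative alkenylation with an organozinc partner. It sets out from iodide 25 and ester 15. Iodide 25 is treated with t-BuLi (2 equiv) in Et2O at −78 °C and then with ZnCl2, which should give chlorido[(1Z,4E)-2,4-dimethyl-6-phenylhexa-1,4-dien-1-yl]zinc F1 with retention. This reagent is coupled with 15 under Ni(acac)2 and 2,2′-bipyridine in THF/DMF at rt, and the route is rejoined at compound 26.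

Step 11. The alkenylcopper intermediate may attack the iodine-bearing alkene carbon with allylic transposition, magnesium–iodine exchange may scramble the alkenyl iodide, or the alkenyllithium may be quenched by the acidic benzylic–allylic CH2 of another molecule. The fallback is a palladium-catalysed alkenyl–allyl coupling of an organozirconium, which needs no lithium or magnesium reagent. It sets out from alkyne 20 and bromide 19. Alkyne 20 is hydrozirconated as in step 10 to the alkenylzirconocene 21, which is not iodinated but treated with 19 (1.5 equiv), Pd(PPh3)4 (5 mol%) and ZnCl2 (20 mol%) in THF at 0 °C → rt. The allylic bromide should ionise at zerovalent palladium faster than the hindered alkenyl iodide adds, and the alkenyl group should be delivered to the unsubstituted CH2 terminus of the allyl ligand. The route is rejoined at compound 25, and no compound outside the list arises (F0).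

Step 5. Under heat and weak acid the hydroxyl β to the pyranone may be lost by dehydration to a dienyl pyranone (the C1′ hydrogens are vinylogously acidic), or the MOM acetal may exchange with the orthoester. The fallback makes the C1′–C2′ bond by cross-coupling, so that no alcohol β to the pyranone is ever formed. It sets out from pyranone 7. The lithium dienolate 9 (LiN(i-Pr)2, THF, −78 °C) is quenched with N-bromosuccinimide to give 6-(bromomethyl)-3-methoxy-4-(methoxymethoxy)-5-methyl-2H-pyran-2-one F2. Separately, purchased methyl pent-4-ynoate undergoes Cp2ZrCl2-catalysed syn-carboalumination with Me3Al (CH2Cl2, water-accelerated, −20 °C) to give methyl (4E)-5-(dimethylalumanyl)-4-methylpent-4-enoate F3. This alkenylalane is coupled in the same flask with the bromide under Pd(PPh3)4 (5 mol%) in THF. The product is ester 13, where the route is rejoined, with the 2′E geometry fixed by the syn-carbometalation.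

Further compounds
F1 | step 12 | chlorido[(1Z,4E)-2,4-dimethyl-6-phenylhexa-1,4-dien-1-yl]zinc | Cl[Zn]/C=C(/C)C/C(C)=C/Cc1ccccc1
F0 | step 11 | none | none
F2 | step 5 | 6-(bromomethyl)-3-methoxy-4-(methoxymethoxy)-5-methyl-2H-pyran-2-one | COc1c(OCOC)c(C)c(CBr)oc1=O
F3 | step 5 | methyl (4E)-5-(dimethylalumanyl)-4-methylpent-4-enoate | COC(=O)CC/C(C)=C/[Al](C)C
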